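A direct plan would set the stereocentre first, by conjugate addition of boronic acid A1 to methyl crotonate A2 under Rh(acac)(C2H4)2 and (R)-BINAP, and lengthen the ester in two steps to β-keto ester A3.
It would C-acylate A3 with the chlorocinnamoyl chloride A4 and close ring C first, as the 4-pyranone-3-carboxylate A5.
Ring A would come last: deprotonation of the side-chain CH2 of A5, C-acetylation and Dieckmann closure on the ester would give the benzylated flavonol A6, and hydrogenolysis the target.
Weakest would be this last annulation: a reaction type untested on a pyranone ester, placed on the most advanced intermediate, at a hindered carbanion beside the stereocentre, under excess LiN(iPr)2 and with C- against O-acylation left open.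
Second, the stereocentre would be made at the outset from a boronic acid prone to protodeboronation and then carried through eight steps, the last C–C bond-forming one with its allylic, benzylic C–H exposed to amide base.
Third, eight steps (five to A3, three to A4) would build two short chains before any ring exists, which would stretch a target with one stereocentre to an eleven-step linear sequence.

**Retrosynthetic overview**

The bond from C8 of ring A (the carbon between O1 and the C7 hydroxyl) to the benzylic CH(CH3) that carries the para-hydroxyaryl (4-hydroxy-3,5-dimethoxyphenyl) ring is the retron of a 1,6-addition of an electron-rich arene to a para-quinone methide; this bond is cut first.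
The key step therefore joins the two halves and sets the only stereocentre in one operation, stereoconvergently, from a racemic benzylic alcohol and a ring A acetophenone under a chiral phosphoric acid.
Ring A is bought as 2,4,6-trihydroxyacetophenone; its single unprotected hydroxyl directs the alkylation to the neighbouring carbon and later becomes O1, so the arylethyl group can only end at C8. Ring C is closed last, by Claisen–Schmidt condensation (C2–C3) and Algar–Flynn–Oyamada oxidation (O1–C2, C3–O).
No annulation of ring A on an advanced intermediate is needed, no carbanion is formed near the stereocentre once it is set (only carbonate, hydroxide, peroxide and hydrogen follow), and each fragment is at most one step from a commodity chemical.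

Key step: step 3

Remark: the sense of induction of the phosphoric acid in step 3 cannot be read from the structures; the route is written for the catalyst enantiomer that gives (R)-6, which a test run would identify.

Step 1
Reactants: 1 1-(2,4,6-trihydroxyphenyl)ethan-1-one (2,4,6-trihydroxyacetophenone)
Product: 2 1-[2,4-bis(benzyloxy)-6-hydroxyphenyl]ethan-1-one
Conditions: BnBr (2.1 equiv), K2CO3 (2.2 equiv), DMF, rt → 50 °C
Reagents that add atoms: benzyl bromide, BrCc1ccccc1
Why: Williamson ether synthesis that should stop at the dibenzyl ether because the last hydroxyl is held in a hydrogen bond to the acetyl carbonyl, which leaves free exactly the oxygen that is to direct the key step and to become O1.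

Step 2
Reactants: 3 1-(4-hydroxy-3,5-dimethoxyphenyl)ethan-1-one (acetosyringone)
Product: 4 rac-1-(4-hydroxy-3,5-dimethoxyphenyl)ethan-1-ol
Conditions: NaBH4 (1.5 equiv), EtOH/THF, 0 °C → rt; aq. NH4Cl, used without storage
Reagents that add atoms: none
Why: Borohydride reduction of the aryl ketone, worked up near neutrality because the para-hydroxybenzylic alcohol ionises easily; that it is racemic is of no consequence for the next step.

Step 3
Reactants: 2 1-[2,4-bis(benzyloxy)-6-hydroxyphenyl]ethan-1-one, 4 rac-1-(4-hydroxy-3,5-dimethoxyphenyl)ethan-1-ol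
Product: 6 1-{4,6-bis(benzyloxy)-2-hydroxy-3-[(1R)-1-(4-hydroxy-3,5-dimethoxyphenyl)ethyl]phenyl}ethan-1-one, via para-quinone methide 5 (not isolated)
Conditions: 3,3'-bis(2,4,6-triisopropylphenyl)-1,1'-binaphthyl-2,2'-diyl hydrogen phosphate (10 mol %) of the required handedness, 2 (1.5 equiv), 4 added over 6 h, toluene/CH2Cl2, 5 Å molecular sieves, 0 °C → rt
Reagents that add atoms: none
Why: Proposed new method: the phosphoric acid should ionise both enantiomers of 4 to the one planar quinone methide 5 (its tautomer 2,6-dimethoxy-4-vinylphenol returns to 5 under the same acid), bind it through P–OH···O=C and P=O···H–O contacts, and deliver the carbon ortho to the hydroxyl of 2 to one face of the exocyclic carbon in a 1,6-addition that ends irreversibly when both rings are aromatic again. The closest known reaction types are the phosphoric acid catalysed enantioselective additions of 2-naphthols, phenols and indoles to para-quinone methides made in the flask from para-hydroxybenzyl alcohols, and the transfer hydrogenation of 1,1-diarylethenes through the same intermediates; an ethylidene quinone methide with an ortho-acylphenol as the arene has not been run. No ring is closed. The new centre, the benzylic carbon of the bridge (R), is controlled by the catalyst alone, whose 3,3'-aryl groups shield one face of bound 5. The step needs attack at C3 and not at C5 of 2, which the substrate secures because C3 lies ortho to the only free hydroxyl and between OH and OBn while C5 sits between two benzyloxy groups; it also needs C- over O-alkylation and mono- over dialkylation, which the reversibility of O-alkylation under acid and the crowding of 6 should provide. Because the free hydroxyl of 2 is the future O1, the arylethyl group can only end at C8 of the flavonol.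

Step 4
Reactants: 6 1-{4,6-bis(benzyloxy)-2-hydroxy-3-[(1R)-1-(4-hydroxy-3,5-dimethoxyphenyl)ethyl]phenyl}ethan-1-one
Product: 7 1-{4,6-bis(benzyloxy)-3-{(1R)-1-[4-(benzyloxy)-3,5-dimethoxyphenyl]ethyl}-2-hydroxyphenyl}ethan-1-one
Conditions: BnBr (1.2 equiv), K2CO3 (1.5 equiv), acetone, 50 °C
Reagents that add atoms: benzyl bromide, BrCc1ccccc1
Why: Williamson ether synthesis at the 4-hydroxy-3,5-dimethoxyphenyl oxygen, while the ring A hydroxyl, chelated to the acetyl group and flanked by two ortho substituents, should stay free for the ring closure; the ether guards the electron-rich phenol against alkaline peroxide.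

Step 5
Reactants: 7 1-{4,6-bis(benzyloxy)-3-{(1R)-1-[4-(benzyloxy)-3,5-dimethoxyphenyl]ethyl}-2-hydroxyphenyl}ethan-1-one, 8 4-(benzyloxy)-3-methoxybenzaldehyde
Product: 9 (2E)-1-{4,6-bis(benzyloxy)-3-{(1R)-1-[4-(benzyloxy)-3,5-dimethoxyphenyl]ethyl}-2-hydroxyphenyl}-3-[4-(benzyloxy)-3-methoxyphenyl]prop-2-en-1-one
Conditions: 8 (1.3 equiv), KOH (aq. 50 %, 10 equiv), EtOH/THF, rt
Reagents that add atoms: none
Why: Claisen–Schmidt condensation (aldol addition of the methyl ketone enolate to the non-enolisable aldehyde, then E1cB loss of water) should give the E-enone, and hydroxide cannot touch the stereocentre, whose C–H is not acidified by any carbonyl group.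

Step 6
Reactants: 9 (2E)-1-{4,6-bis(benzyloxy)-3-{(1R)-1-[4-(benzyloxy)-3,5-dimethoxyphenyl]ethyl}-2-hydroxyphenyl}-3-[4-(benzyloxy)-3-methoxyphenyl]prop-2-en-1-one
Product: 11 5,7-bis(benzyloxy)-2-[4-(benzyloxy)-3-methoxyphenyl]-8-{(1R)-1-[4-(benzyloxy)-3,5-dimethoxyphenyl]ethyl}-3-hydroxy-4H-chromen-4-one, via dihydroflavonol 10 (not isolated)
Conditions: H2O2 (aq. 30 %, 6 equiv), NaOH (aq. 2 M, 5 equiv), MeOH/THF, 0 °C → rt; AcOH to pH 5
Reagents that add atoms: hydrogen peroxide, OO
Why: Algar–Flynn–Oyamada reaction, in which alkaline peroxide oxidises the enone and the 2'-phenoxide closes ring C in the 6-endo mode at the β-carbon to give 10, which excess peroxide dehydrogenates to the flavonol; the two centres of 10 are lost again, and since only one oxygen ortho to the ketone is free, O1 can only be the one next to C8.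

Step 7
Reactants: 11 5,7-bis(benzyloxy)-2-[4-(benzyloxy)-3-methoxyphenyl]-8-{(1R)-1-[4-(benzyloxy)-3,5-dimethoxyphenyl]ethyl}-3-hydroxy-4H-chromen-4-one
Product: 12 3,5,7-trihydroxy-2-(4-hydroxy-3-methoxyphenyl)-8-[(1R)-1-(4-hydroxy-3,5-dimethoxyphenyl)ethyl]-4H-chromen-4-one
Conditions: H2 (1 atm), Pd/C (10 wt% Pd), THF/MeOH, rt
Reagents that add atoms: none
Why: Hydrogenolysis of the four benzyl ethers on palladium under neutral conditions, which should leave the tetrasubstituted C2=C3 bond, the methyl ethers and the diarylethane C–C bonds, and with them the stereocentre, untouched.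

**Compound list**

1 | 1-(2,4,6-trihydroxyphenyl)ethan-1-one (2,4,6-trihydroxyacetophenone) | CC(=O)c1c(O)cc(O)cc1O | starting material
2 | 1-[2,4-bis(benzyloxy)-6-hydroxyphenyl]ethan-1-one | CC(=O)c1c(O)cc(OCc2ccccc2)cc1OCc1ccccc1 | intermediate
3 | 1-(4-hydroxy-3,5-dimethoxyphenyl)ethan-1-one (acetosyringone) | CC(=O)c1cc(OC)c(O)c(OC)c1 | starting material
4 | rac-1-(4-hydroxy-3,5-dimethoxyphenyl)ethan-1-ol | CC(O)c1cc(OC)c(O)c(OC)c1 | intermediate
5 | 4-ethylidene-2,6-dimethoxycyclohexa-2,5-dien-1-one (not isolated) | CC=C1C=C(OC)C(=O)C(OC)=C1 | intermediate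
6 | 1-{4,6-bis(benzyloxy)-2-hydroxy-3-[(1R)-1-(4-hydroxy-3,5-dimethoxyphenyl)ethyl]phenyl}ethan-1-one | CC(=O)c1c(O)c([C@H](C)c2cc(OC)c(O)c(OC)c2)c(OCc2ccccc2)cc1OCc1ccccc1 | intermediate
7 | 1-{4,6-bis(benzyloxy)-3-{(1R)-1-[4-(benzyloxy)-3,5-dimethoxyphenyl]ethyl}-2-hydroxyphenyl}ethan-1-one | CC(=O)c1c(O)c([C@H](C)c2cc(OC)c(OCc3ccccc3)c(OC)c2)c(OCc2ccccc2)cc1OCc1ccccc1 | intermediate
8 | 4-(benzyloxy)-3-methoxybenzaldehyde | COc1cc(C=O)ccc1OCc1ccccc1 | starting material
9 | (2E)-1-{4,6-bis(benzyloxy)-3-{(1R)-1-[4-(benzyloxy)-3,5-dimethoxyphenyl]ethyl}-2-hydroxyphenyl}-3-[4-(benzyloxy)-3-methoxyphenyl]prop-2-en-1-one | COc1cc(/C=C/C(=O)c2c(O)c([C@H](C)c3cc(OC)c(OCc4ccccc4)c(OC)c3)c(OCc3ccccc3)cc2OCc2ccccc2)ccc1OCc1ccccc1 | intermediate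
10 | 5,7-bis(benzyloxy)-2-[4-(benzyloxy)-3-methoxyphenyl]-8-{(1R)-1-[4-(benzyloxy)-3,5-dimethoxyphenyl]ethyl}-3-hydroxy-2,3-dihydro-4H-chromen-4-one (2,3-trans, both diastereomers, not isolated) | COc1cc(C2Oc3c([C@H](C)c4cc(OC)c(OCc5ccccc5)c(OC)c4)c(OCc4ccccc4)cc(OCc4ccccc4)c3C(=O)C2O)ccc1OCc1ccccc1 | intermediate
11 | 5,7-bis(benzyloxy)-2-[4-(benzyloxy)-3-methoxyphenyl]-8-{(1R)-1-[4-(benzyloxy)-3,5-dimethoxyphenyl]ethyl}-3-hydroxy-4H-chromen-4-one | COc1cc(-c2oc3c([C@H](C)c4cc(OC)c(OCc5ccccc5)c(OC)c4)c(OCc4ccccc4)cc(OCc4ccccc4)c3c(=O)c2O)ccc1OCc1ccccc1 | intermediate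
12 | 3,5,7-trihydroxy-2-(4-hydroxy-3-methoxyphenyl)-8-[(1R)-1-(4-hydroxy-3,5-dimethoxyphenyl)ethyl]-4H-chromen-4-one (CNP0261887.1) | COc1cc(-c2oc3c([C@H](C)c4cc(OC)c(O)c(OC)c4)c(O)cc(O)c3c(=O)c2O)ccc1O | target

**Step count and risks**

Total step count: 7. Longest linear sequence: 6 steps (steps 1, 3, 4, 5, 6, 7).

Steps most likely to fail:

Step 3 (proposed new method). The hydroxyl of 2 is tied to the acetyl carbonyl by an internal hydrogen bond, so the second catalyst contact may be weak and facial selection poor. The deactivated arene may also react so slowly that the quinone methide oligomerises through its vinylphenol tautomer, and some attack at C5 may occur. The fallback uses known reactions only, sets out from 2 and 3 and comes back at 7. Iodination of 2 ortho to the free hydroxyl (benzyltrimethylammonium dichloroiodate, CaCO3, CH2Cl2/MeOH) would give 1-[4,6-bis(benzyloxy)-2-hydroxy-3-iodophenyl]ethan-1-one F1. Benzylation of 3 (BnBr, K2CO3) would give 1-[4-(benzyloxy)-3,5-dimethoxyphenyl]ethan-1-one F2, and condensation with 4-methylbenzenesulfonohydrazide would give N'-{(1E)-1-[4-(benzyloxy)-3,5-dimethoxyphenyl]ethylidene}-4-methylbenzenesulfonohydrazide F3. Barluenga coupling of F1 with F3 (Pd2(dba)3, 2-dicyclohexylphosphino-2',4',6'-triisopropylbiphenyl, LiOtBu, dioxane, 90 °C) would give the diarylethene 1-{4,6-bis(benzyloxy)-3-{1-[4-(benzyloxy)-3,5-dimethoxyphenyl]ethenyl}-2-hydroxyphenyl}ethan-1-one F4. Transfer hydrogenation of F4 with diethyl 2,6-dimethyl-1,4-dihydropyridine-3,5-dicarboxylate and a chiral phosphoric acid, a known reaction of 2-(1-arylvinyl)phenols that runs through the ortho-quinone methide of ring A, would set the centre by hydride delivery and give 7.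

Step 6. The phenoxide may close on the α-carbon (5-exo) to an aurone instead of the 6-endo closure, a course favoured by the 6'-benzyloxy group and by the crowding of the 2'-oxygen between the carbonyl and the arylethyl group. The fallback sets out from 7, bypasses step 5 as well, and comes back at 11. Commercial 4-(benzyloxy)-3-methoxybenzoic acid would be turned into 4-(benzyloxy)-3-methoxybenzoyl chloride F5 with (COCl)2. The dianion of 7 (LiN(SiMe3)2, THF, −78 °C) would be C-acylated by F5 in the one-pot variant of the Baker–Venkataraman synthesis to give 1-{4,6-bis(benzyloxy)-3-{(1R)-1-[4-(benzyloxy)-3,5-dimethoxyphenyl]ethyl}-2-hydroxyphenyl}-3-[4-(benzyloxy)-3-methoxyphenyl]propane-1,3-dione F6. Cyclodehydration (TsOH cat., toluene, 80 °C) would give 5,7-bis(benzyloxy)-2-[4-(benzyloxy)-3-methoxyphenyl]-8-{(1R)-1-[4-(benzyloxy)-3,5-dimethoxyphenyl]ethyl}-4H-chromen-4-one F7. Epoxidation with dimethyldioxirane (acetone/CH2Cl2) would give 4,6-bis(benzyloxy)-1a-[4-(benzyloxy)-3-methoxyphenyl]-3-{(1R)-1-[4-(benzyloxy)-3,5-dimethoxyphenyl]ethyl}-1a,7a-dihydro-7H-oxireno[2,3-b]chromen-7-one F8, which a trace of TsOH would isomerise to 11.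

Step 7. Cleavage of the hindered benzyl ethers (the one between two methoxy groups, the one at O5) may stay incomplete, or the C2=C3 bond may be saturated on long exposure to the catalyst. The fallback sets out from 11 and comes back at 12: a non-reductive Lewis acid debenzylation with BCl3 and pentamethylbenzene as benzyl cation scavenger (CH2Cl2, −78 °C), which makes no new intermediate.

**Further compounds**

F1 | step 3 | 1-[4,6-bis(benzyloxy)-2-hydroxy-3-iodophenyl]ethan-1-one | CC(=O)c1c(O)c(I)c(OCc2ccccc2)cc1OCc1ccccc1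
F2 | step 3 | 1-[4-(benzyloxy)-3,5-dimethoxyphenyl]ethan-1-one | CC(=O)c1cc(OC)c(OCc2ccccc2)c(OC)c1
F3 | step 3 | N'-{(1E)-1-[4-(benzyloxy)-3,5-dimethoxyphenyl]ethylidene}-4-methylbenzenesulfonohydrazide | C/C(=N\NS(=O)(=O)c1ccc(C)cc1)c1cc(OC)c(OCc2ccccc2)c(OC)c1
F4 | step 3 | 1-{4,6-bis(benzyloxy)-3-{1-[4-(benzyloxy)-3,5-dimethoxyphenyl]ethenyl}-2-hydroxyphenyl}ethan-1-one | CC(=O)c1c(O)c(C(=C)c2cc(OC)c(OCc3ccccc3)c(OC)c2)c(OCc2ccccc2)cc1OCc1ccccc1
F5 | step 6 | 4-(benzyloxy)-3-methoxybenzoyl chloride | COc1cc(C(=O)Cl)ccc1OCc1ccccc1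
F6 | step 6 | 1-{4,6-bis(benzyloxy)-3-{(1R)-1-[4-(benzyloxy)-3,5-dimethoxyphenyl]ethyl}-2-hydroxyphenyl}-3-[4-(benzyloxy)-3-methoxyphenyl]propane-1,3-dione | COc1cc(C(=O)CC(=O)c2c(O)c([C@H](C)c3cc(OC)c(OCc4ccccc4)c(OC)c3)c(OCc3ccccc3)cc2OCc2ccccc2)ccc1OCc1ccccc1
F7 | step 6 | 5,7-bis(benzyloxy)-2-[4-(benzyloxy)-3-methoxyphenyl]-8-{(1R)-1-[4-(benzyloxy)-3,5-dimethoxyphenyl]ethyl}-4H-chromen-4-one | COc1cc(-c2cc(=O)c3c(OCc4ccccc4)cc(OCc4ccccc4)c([C@H](C)c4cc(OC)c(OCc5ccccc5)c(OC)c4)c3o2)ccc1OCc1ccccc1
F8 | step 6 | 4,6-bis(benzyloxy)-1a-[4-(benzyloxy)-3-methoxyphenyl]-3-{(1R)-1-[4-(benzyloxy)-3,5-dimethoxyphenyl]ethyl}-1a,7a-dihydro-7H-oxireno[2,3-b]chromen-7-one (both epoxide diastereomers) | COc1cc(C23Oc4c([C@H](C)c5cc(OC)c(OCc6ccccc6)c(OC)c5)c(OCc5ccccc5)cc(OCc5ccccc5)c4C(=O)C2O3)ccc1OCc1ccccc1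
F0 | step 7 | none | none
A1 | direct plan | [4-(benzyloxy)-3,5-dimethoxyphenyl]boronic acid | COc1cc(B(O)O)cc(OC)c1OCc1ccccc1
A2 | direct plan | methyl (E)-but-2-enoate | C/C=C/C(=O)OC
A3 | direct plan | methyl (5S)-5-[4-(benzyloxy)-3,5-dimethoxyphenyl]-3-oxohexanoate | COC(=O)CC(=O)C[C@H](C)c1cc(OC)c(OCc2ccccc2)c(OC)c1
A4 | direct plan | 2-(benzyloxy)-3-[4-(benzyloxy)-3-methoxyphenyl]-3-chloroprop-2-enoyl chloride (E/Z mixture) | O=C(Cl)C(OCc1ccccc1)=C(Cl)c1ccc(OCc2ccccc2)c(OC)c1
A5 | direct plan | methyl 5-(benzyloxy)-6-[4-(benzyloxy)-3-methoxyphenyl]-2-{(2S)-2-[4-(benzyloxy)-3,5-dimethoxyphenyl]propyl}-4-oxo-4H-pyran-3-carboxylate | COC(=O)c1c(C[C@H](C)c2cc(OC)c(OCc3ccccc3)c(OC)c2)oc(-c2ccc(OCc3ccccc3)c(OC)c2)c(OCc2ccccc2)c1=O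
A6 | direct plan | 3-(benzyloxy)-2-[4-(benzyloxy)-3-methoxyphenyl]-8-{(1R)-1-[4-(benzyloxy)-3,5-dimethoxyphenyl]ethyl}-5,7-dihydroxy-4H-chromen-4-one | COc1cc(-c2oc3c([C@H](C)c4cc(OC)c(OCc5ccccc5)c(OC)c4)c(O)cc(O)c3c(=O)c2OCc2ccccc2)ccc1OCc1ccccc1
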